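**Plan**

- Ring B (B1 bridge-bearing carbon, B2 C–O, B3 CMe2, B4 C–O, B5 acetyl-bearing carbon, B6 C–O) has oxygen on alternate carbons and a quaternary B3. A cyclobutenone–alkoxyalkyne annulation lays down exactly this pattern, and B3 forces it to stop at a cyclohexadienone instead of a phenol.
- Retrosynthesis: first the two O–benzyl bonds, the B5–acetyl bond and the two enol-ether alkyl groups are removed. Then B2–B1 and B6–B5 are cut together, giving 3-ethoxy-4,4-dimethylcyclobutenone and an arylmethyl methoxyalkyne. Last, the bridge CH2–C(sp) bond and the ring-A formyl carbon are cut back to flopropione.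
- Forward: ring A is present from the start and is dressed by methylation, formylation, benzylation, reduction, bromination and Stille alkynylation. The four-membered ring is made separately from dimethylketene and ethoxyacetylene. Ring B closes in the annulation; hydrolysis, C-acetylation and hydrogenolysis finish the route.
- Stereochemistry: the target is achiral, so no step has to set or protect a stereocentre.
- Design points: a methyl ynol ether (no retro-ene loss of alkene on heating), benzyl ethers on ring A (no O–H to trap ketenes), and a neutral tin–palladium alkynylation that spares the ring-A ketone.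

Key step: step 9

Remark: ring B is a β-triketone; it is written throughout in the 3,5-dihydroxy-2,5-dienone tautomer of the given structure, and ring A is the aromatic ring.

**Step 1**
Reactants: 1 isobutyryl chloride; 2 ethoxyacetylene
Product: 4 3-ethoxy-4,4-dimethylcyclobut-2-en-1-one, via dimethylketene 3 (not isolated)
Conditions: Et3N, Et2O, 0 °C → reflux (2 as hexane solution, 1.5 equiv)
Reagents that add atoms: none
Why: Dehydrochlorination of 1 gives dimethylketene, which should undergo the regioselective thermal [2+2] ketene–alkyne cycloaddition with the ynol ether, whose nucleophilic terminal carbon bonds to the ketene carbonyl carbon so that the ethoxy group ends next to the gem-dimethyl carbon.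

**Step 2**
Reactants: 5 chloroacetaldehyde dimethyl acetal
Product: 7 tributyl(methoxyethynyl)stannane, via lithium methoxyacetylide 6 (not isolated)
Conditions: Et2NH, n-BuLi (3.1 equiv each), THF, 0 °C; then Bu3SnCl, −78 °C → rt
Reagents that add atoms: tributyltin chloride, CCCC[Sn](Cl)(CCCC)CCCC
Why: Three equivalents of lithium amide should effect two β-eliminations (methanol, then HCl) and deprotonation to the alkoxyacetylide, the standard entry to metal alkoxyacetylides, and stannylation of an acetylide by a trialkyltin chloride is routine; the methyl ether is chosen because it has no β-hydrogen for retro-ene fragmentation at the temperature of step 9.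

**Step 3**
Reactants: 8 flopropione (2',4',6'-trihydroxypropiophenone)
Product: 9 1-(2,6-dihydroxy-4-methoxyphenyl)propan-1-one
Conditions: Me2SO4 (1.0 equiv), K2CO3 (1.0 equiv), acetone, rt
Reagents that add atoms: dimethyl sulfate, COS(=O)(=O)OC
Why: Williamson O-methylation with one equivalent of base and electrophile should go to the 4-hydroxyl, the only one not hydrogen-bonded to the ketone and the most acidic.

**Step 4**
Reactants: 9 1-(2,6-dihydroxy-4-methoxyphenyl)propan-1-one
Product: 11 2,4-dihydroxy-6-methoxy-3-propanoylbenzaldehyde, via chloro(methoxy)methyl arene 10 (not isolated)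
Conditions: Cl2CHOMe, TiCl4, CH2Cl2, −10 → 0 °C; then 1 M aq. HCl
Reagents that add atoms: dichloromethyl methyl ether, COC(Cl)Cl; water, O
Why: Rieche formylation should deliver the electrophile ortho to a titanium-bound phenoxide (the two free ring positions are equivalent by symmetry), aqueous work-up hydrolyses the α-chloro ether to the aldehyde, and the new formyl group deactivates the ring against a second substitution.

**Step 5**
Reactants: 11 2,4-dihydroxy-6-methoxy-3-propanoylbenzaldehyde
Product: 12 2,4-bis(benzyloxy)-6-methoxy-3-propanoylbenzaldehyde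
Conditions: BnBr (2.5 equiv), K2CO3, Bu4NI (cat.), DMF, 60 °C
Reagents that add atoms: benzyl bromide, BrCc1ccccc1
Why: Williamson benzylation under forcing but standard conditions should etherify both chelated phenols, removing every O–H that could later intercept a ketene.

**Step 6**
Reactants: 12 2,4-bis(benzyloxy)-6-methoxy-3-propanoylbenzaldehyde
Product: 13 1-[2,6-bis(benzyloxy)-3-(hydroxymethyl)-4-methoxyphenyl]propan-1-one
Conditions: NaBH4, THF–MeOH, −20 °C
Reagents that add atoms: none
Why: Chemoselective borohydride reduction should take the aldehyde far faster than the ethyl ketone, which is flanked by two ortho benzyloxy groups and twisted out of the ring plane.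

**Step 7**
Reactants: 13 1-[2,6-bis(benzyloxy)-3-(hydroxymethyl)-4-methoxyphenyl]propan-1-one
Product: 14 1-[2,6-bis(benzyloxy)-3-(bromomethyl)-4-methoxyphenyl]propan-1-one
Conditions: CBr4, PPh3, CH2Cl2, 0 °C; used crude at once
Reagents that add atoms: carbon tetrabromide, BrC(Br)(Br)Br
Why: The Appel reaction should give the bromide under neutral conditions, avoiding the HBr that would ionise this trialkoxybenzyl system.

**Step 8**
Reactants: 14 1-[2,6-bis(benzyloxy)-3-(bromomethyl)-4-methoxyphenyl]propan-1-one; 7 tributyl(methoxyethynyl)stannane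
Product: 15 1-[2,6-bis(benzyloxy)-4-methoxy-3-(3-methoxyprop-2-yn-1-yl)phenyl]propan-1-one
Conditions: Pd(PPh3)4 (5 mol %), THF, 50 °C; chromatography on Et3N-deactivated silica
Reagents that add atoms: none
Why: In this Stille coupling, oxidative addition of zerovalent palladium to the benzylic bromide is fast, alkynyl is the best-transferring group on tin, and the neutral conditions spare the enolisable ring-A ketone that a lithium acetylide would attack or deprotonate.

**Step 9**
Reactants: 4 3-ethoxy-4,4-dimethylcyclobut-2-en-1-one; 15 1-[2,6-bis(benzyloxy)-4-methoxy-3-(3-methoxyprop-2-yn-1-yl)phenyl]propan-1-one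
Product: 19 2-{[2,4-bis(benzyloxy)-6-methoxy-3-propanoylphenyl]methyl}-5-ethoxy-3-methoxy-6,6-dimethylcyclohexa-2,4-dien-1-one, via vinylketene 16 (not isolated), via vinylcyclobutenone 17 (not isolated), via dienylketene 18 (not isolated)
Conditions: 4 (3 equiv), PhMe, 145 °C, sealed tube, argon
Reagents that add atoms: none
Why: Proposed new method: heating should open 4 by a four-electron conrotatory electrocyclic reaction (B2–B3 breaks) to vinylketene 16, whose ketene carbon B2 is attacked by the nucleophilic, arylmethyl-bearing carbon of the ynol ether, so that a [2+2] addition forms B2–B1 and B5–B6 and gives 17; 17 then opens (B2–B5 breaks) to dienylketene 18, and a six-electron disrotatory electrocyclisation onto the CMe2 terminus re-forms B2–B3 and closes ring B. The closest known reaction type is the Danheiser benzannulation of cyclobutenones with alkoxy- and siloxyalkynes, which ends in tautomerisation to a phenol; here the quaternary B3 forbids that last event, and thermal opening of a 3-alkoxy-4,4-disubstituted cyclobutenone has its analogy in the rearrangement of 3-alkoxy-4,4-diarylcyclobutenones to naphthols. Ring B therefore closes in the 6π-electrocyclic mode, with all three ring oxygens already in place. No stereocentre is formed in 19; the one in 17 is racemic and transient. The step needs the regiochemistry of the ketene–alkyne addition, which the polarisation of the ynol ether secures by placing B1 between the B2 ketone and B6. It also needs ketenes that meet no O–H group and an alkyne that survives the temperature demanded by the reluctant 3-alkoxycyclobutenone; the benzyl ethers of ring A, the methyl ynol ether and an excess of 4 secure this.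

**Step 10**
Reactants: 19 2-{[2,4-bis(benzyloxy)-6-methoxy-3-propanoylphenyl]methyl}-5-ethoxy-3-methoxy-6,6-dimethylcyclohexa-2,4-dien-1-one
Product: 20 2-{[2,4-bis(benzyloxy)-6-methoxy-3-propanoylphenyl]methyl}-3,5-dihydroxy-4,4-dimethylcyclohexa-2,5-dien-1-one
Conditions: 2 M aq. HCl, THF, rt → 40 °C
Reagents that add atoms: water, O
Why: Acid hydrolysis of both enol ethers (a vinylogous ester and its vinylogue) by C-protonation and addition of water should give the enolised β-triketone, while benzyl aryl ethers are stable to dilute aqueous acid.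

**Step 11**
Reactants: 20 2-{[2,4-bis(benzyloxy)-6-methoxy-3-propanoylphenyl]methyl}-3,5-dihydroxy-4,4-dimethylcyclohexa-2,5-dien-1-one
Product: 22 2-acetyl-6-{[2,4-bis(benzyloxy)-6-methoxy-3-propanoylphenyl]methyl}-3,5-dihydroxy-4,4-dimethylcyclohexa-2,5-dien-1-one, via enol acetate 21 (not isolated)
Conditions: Ac2O (1.1 equiv), Et3N (2.2 equiv), DMAP (0.3 equiv), CH2Cl2, 0 °C → rt; then 1 M aq. HCl
Reagents that add atoms: acetic anhydride, CC(=O)OC(C)=O
Why: O-acetylation followed by DMAP-mediated O-to-C acyl transfer is the standard route to 2-acyl cyclic 1,3-diones; B5 is the only ring carbon still bearing hydrogen and transfer to the substituted B1 would be reversible, so the chelated 2-acyl triketone should be the thermodynamic sink (the enol acetate is drawn on the B4 oxygen, and a regioisomeric ester would funnel to the same product).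

**Step 12**
Reactants: 22 2-acetyl-6-{[2,4-bis(benzyloxy)-6-methoxy-3-propanoylphenyl]methyl}-3,5-dihydroxy-4,4-dimethylcyclohexa-2,5-dien-1-one
Product: 23 2-acetyl-6-[(2,4-dihydroxy-6-methoxy-3-propanoylphenyl)methyl]-3,5-dihydroxy-4,4-dimethylcyclohexa-2,5-dien-1-one (CNP0241167.0)
Conditions: H2 (1 atm), 10% Pd/C, EtOAc, rt
Reagents that add atoms: none
Why: Catalytic hydrogenolysis should cleave the two benzyl ethers while the tetrasubstituted, hydrogen-bonded enol double bonds and the aryl ketone are left untouched under these mild conditions.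

**Compound list**

1 | isobutyryl chloride | CC(C)C(=O)Cl | starting material
2 | ethoxyacetylene | CCOC#C | starting material
3 | dimethylketene | CC(C)=C=O | intermediate (not isolated)
4 | 3-ethoxy-4,4-dimethylcyclobut-2-en-1-one | CCOC1=CC(=O)C1(C)C | intermediate
5 | chloroacetaldehyde dimethyl acetal | COC(CCl)OC | starting material
6 | lithium methoxyacetylide | [Li]C#COC | intermediate (not isolated)
7 | tributyl(methoxyethynyl)stannane | CCCC[Sn](CCCC)(CCCC)C#COC | intermediate
8 | flopropione (2',4',6'-trihydroxypropiophenone) | CCC(=O)c1c(O)cc(O)cc1O | starting material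
9 | 1-(2,6-dihydroxy-4-methoxyphenyl)propan-1-one | CCC(=O)c1c(O)cc(OC)cc1O | intermediate
10 | 1-{3-[chloro(methoxy)methyl]-2,6-dihydroxy-4-methoxyphenyl}propan-1-one (racemic, titanium-bound in the flask) | CCC(=O)c1c(O)cc(OC)c(C(Cl)OC)c1O | intermediate (not isolated)
11 | 2,4-dihydroxy-6-methoxy-3-propanoylbenzaldehyde | CCC(=O)c1c(O)cc(OC)c(C=O)c1O | intermediate
12 | 2,4-bis(benzyloxy)-6-methoxy-3-propanoylbenzaldehyde | CCC(=O)c1c(OCc2ccccc2)cc(OC)c(C=O)c1OCc1ccccc1 | intermediate
13 | 1-[2,6-bis(benzyloxy)-3-(hydroxymethyl)-4-methoxyphenyl]propan-1-one | CCC(=O)c1c(OCc2ccccc2)cc(OC)c(CO)c1OCc1ccccc1 | intermediate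
14 | 1-[2,6-bis(benzyloxy)-3-(bromomethyl)-4-methoxyphenyl]propan-1-one | CCC(=O)c1c(OCc2ccccc2)cc(OC)c(CBr)c1OCc1ccccc1 | intermediate
15 | 1-[2,6-bis(benzyloxy)-4-methoxy-3-(3-methoxyprop-2-yn-1-yl)phenyl]propan-1-one | CCC(=O)c1c(OCc2ccccc2)cc(OC)c(CC#COC)c1OCc1ccccc1 | intermediate
16 | 3-ethoxy-4-methylpenta-1,3-dien-1-one (vinylketene) | CCOC(C=C=O)=C(C)C | intermediate (not isolated)
17 | 2-{[2,4-bis(benzyloxy)-6-methoxy-3-propanoylphenyl]methyl}-4-(1-ethoxy-2-methylprop-1-en-1-yl)-3-methoxycyclobut-2-en-1-one (racemic) | CCC(=O)c1c(OCc2ccccc2)cc(OC)c(CC2=C(OC)C(C(OCC)=C(C)C)C2=O)c1OCc1ccccc1 | intermediate (not isolated)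
18 | (3E)-2-{[2,4-bis(benzyloxy)-6-methoxy-3-propanoylphenyl]methyl}-5-ethoxy-3-methoxy-6-methylhepta-1,3,5-trien-1-one (ketene carbon and ethoxyalkenyl group cis across the central double bond) | CCC(=O)c1c(OCc2ccccc2)cc(OC)c(CC(=C=O)/C(OC)=C\C(OCC)=C(C)C)c1OCc1ccccc1 | intermediate (not isolated)
19 | 2-{[2,4-bis(benzyloxy)-6-methoxy-3-propanoylphenyl]methyl}-5-ethoxy-3-methoxy-6,6-dimethylcyclohexa-2,4-dien-1-one | CCOC1=CC(OC)=C(Cc2c(OC)cc(OCc3ccccc3)c(C(=O)CC)c2OCc2ccccc2)C(=O)C1(C)C | intermediate
20 | 2-{[2,4-bis(benzyloxy)-6-methoxy-3-propanoylphenyl]methyl}-3,5-dihydroxy-4,4-dimethylcyclohexa-2,5-dien-1-one | CCC(=O)c1c(OCc2ccccc2)cc(OC)c(CC2=C(O)C(C)(C)C(O)=CC2=O)c1OCc1ccccc1 | intermediate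
21 | 4-{[2,4-bis(benzyloxy)-6-methoxy-3-propanoylphenyl]methyl}-5-hydroxy-6,6-dimethyl-3-oxocyclohexa-1,4-dien-1-yl acetate (enol acetate) | CCC(=O)c1c(OCc2ccccc2)cc(OC)c(CC2=C(O)C(C)(C)C(OC(C)=O)=CC2=O)c1OCc1ccccc1 | intermediate (not isolated)
22 | 2-acetyl-6-{[2,4-bis(benzyloxy)-6-methoxy-3-propanoylphenyl]methyl}-3,5-dihydroxy-4,4-dimethylcyclohexa-2,5-dien-1-one | CCC(=O)c1c(OCc2ccccc2)cc(OC)c(CC2=C(O)C(C)(C)C(O)=C(C(C)=O)C2=O)c1OCc1ccccc1 | intermediate
23 | 2-acetyl-6-[(2,4-dihydroxy-6-methoxy-3-propanoylphenyl)methyl]-3,5-dihydroxy-4,4-dimethylcyclohexa-2,5-dien-1-one | CCC(=O)c1c(O)cc(OC)c(CC2=C(O)C(C)(C)C(O)=C(C(C)=O)C2=O)c1O | target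

**Step count and risks**

Total step count: 12. Longest linear sequence: 10 steps (steps 3 to 12, from flopropione).

Steps most likely to fail:

Step 9. The 3-alkoxycyclobutenone may not open at a useful rate, or the vinylketene may reclose, dimerise or suffer a 1,5-hydrogen shift from a methyl group faster than the alkyne intercepts it. The fallback sets out from benzylic alcohol 13 and brings ring B in ready-made. Commercial 2',4',6'-trihydroxyacetophenone would be gem-dimethylated on carbon (MeI, NaOMe, MeOH) to acetylfilicinic acid F1. The single remaining ring C–H of F1 would then be alkylated by the trialkoxybenzyl cation generated from 13 (cat. p-TsOH, CH2Cl2, rt, excess F1), a Friedel–Crafts-type dehydrative benzylation of a cyclic β-triketone of the kind used to make methylene-bridged acylphloroglucinols. This gives 22 directly, where the route is rejoined for step 12; steps 7 to 11 are not needed.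

Step 8. The trialkoxybenzyl bromide may ionise and alkylate the free ring-A carbon of a second molecule before oxidative addition, and the ynol ether may be hydrated on the metal or on silica. The fallback sets out from alcohol 13 and avoids any benzylic halide. Acylation with methyl chloroformate and pyridine would give the storable [2,4-bis(benzyloxy)-6-methoxy-3-propanoylphenyl]methyl methyl carbonate F2. F2 would then be coupled with stannane 7 under zerovalent palladium with a bidentate phosphine (Pd2(dba)3, DPPF, toluene, 80 °C). Here the carbonate ionises only on the metal, to an η3-benzyl palladium methoxide that transmetalates with tin and loses CO2. The route is rejoined at 15.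

Step 11. O-Acetylation may stall without onward O-to-C transfer, or the acyl group may lodge on the already substituted B1. The fallback sets out from 20 and builds the acetyl group by condensation instead of acyl transfer. N,N-Dimethylacetamide dimethyl acetal (toluene, 60 °C) would condense at the only methylene-active carbon B5 to give the vinylogous amide 2-{[2,4-bis(benzyloxy)-6-methoxy-3-propanoylphenyl]methyl}-6-[1-(dimethylamino)ethylidene]-3-hydroxy-4,4-dimethylcyclohex-2-ene-1,5-dione F3. Hydrolysis of F3 (1 M aq. HCl, THF) would release dimethylamine and give 22, where the route is rejoined.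

**Further compounds**

F1 | step 9 | acetylfilicinic acid (2-acetyl-3,5-dihydroxy-4,4-dimethylcyclohexa-2,5-dien-1-one) | CC(=O)C1=C(O)C(C)(C)C(O)=CC1=O
F2 | step 8 | [2,4-bis(benzyloxy)-6-methoxy-3-propanoylphenyl]methyl methyl carbonate | CCC(=O)c1c(OCc2ccccc2)cc(OC)c(COC(=O)OC)c1OCc1ccccc1
F3 | step 11 | 2-{[2,4-bis(benzyloxy)-6-methoxy-3-propanoylphenyl]methyl}-6-[1-(dimethylamino)ethylidene]-3-hydroxy-4,4-dimethylcyclohex-2-ene-1,5-dione | CCC(=O)c1c(OCc2ccccc2)cc(OC)c(CC2=C(O)C(C)(C)C(=O)C(=C(C)N(C)C)C2=O)c1OCc1ccccc1
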